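In amounts, the flask and the maple run share 5.0 × 10⁻⁴ M of substrate and differ in catalyst, 0.2 mol% against 0.3 mol%.

| flask | substrate | catalyst | remark | time |
|---|---|---|---|---|
| larch | 2.5 × 10⁻⁴ M | 0.2 mol% | run made earlier |  |
| ash | 0.0010 M | 0.2 mol% | run made earlier |  |
| maple | 5.0 × 10⁻⁴ M | 0.3 mol% | run made earlier |  |
| flask | 5.0 × 10⁻⁴ M | 0.2 mol% |  | 2.5 min |

| run | time / min | target / % |
|---|---|---|
| larch | 0.200 | 2.9 |
| larch | 0.500 | 7.3 |
| larch | 1.33 | 9.7 |
| larch | 3.00 | 10.4 |
| ash | 0.200 | 17.2 |
| ash | 0.500 | 21.2 |
| ash | 1.33 | 17.9 |
| ash | 3.00 | 13.2 |
| maple | 0.200 | 11.4 |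
| maple | 0.500 | 16.9 |
| maple | 1.33 | 14.5 |
| maple | 3.00 | 11.1 |

(each reading ± 1 percentage point)

1. the best time, 2.5 min at the latest, for target
2. the amount of target, in percent of the substrate charged, at that time
3. the first time at which target reaches 7.5 %, in the same percent, in min

- steps under discussion: substrate + catalyst <-> target + catalyst; substrate <-> isomer of the product

The isomerisation takes no catalyst, while the catalysed step, if the catalyst stays intact, is pseudo-first-order in substrate at a rate proportional to the catalyst concentration C, the substrate charge times the loading. So I compared the runs by C. The flask has 1.00 × 10⁻⁶ M and maple 1.50 × 10⁻⁶ M, so the flask has 0.667 of maple's C, and its catalysed step runs slower than maple's.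

The highest readings of target rose with C, from 10.4 % in larch at 5.00 × 10⁻⁷ M to 21.2 % in ash at 2.00 × 10⁻⁶ M. Working in powers of ten, I divided that rise by the 0.602 decades between the two runs and got 18 percentage points. This is the decade gain g, the rise of the highest target reading per decade of C. The flask lies 0.176 decades below maple, so from maple's reading of 16.9 % I expected a highest target of 13.7 % in the flask, uncertain by at least the scatter of that reading, 1 point.

A catalyst shifts no equilibrium, and at 3.00 min the readings spanned 2.8 points, less than the 11 points between the highest readings. So I expected the flask to end close to maple's 11.1 %.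

The forecast, “The flask sits between maple and larch”, gave 14 % at 0.85 min, with the asked amount first reached at 0.2 min.

The flask gave 15.0 % at 0.877 min, reached the asked amount first at 0.164 min, and held 12.0 % of target at 2.50 min.

    substrate + catalyst ⇌ target + catalyst, rate k1*[substrate]*[catalyst] forward; the back reaction follows from the equilibrium constant (K = 1.00, k = 10100 /M/s)
    substrate ⇌ isomer of the product (K = 9.12, k = 0.0390 /s)

The neighbouring flask was charged with 0.0020 M of substrate at the same loading, so its C was 4.00 × 10⁻⁶ M, which lies 0.301 decades above ash. With g, I reckoned its highest target from ash's reading as 26.6 %. The simulation of that neighbouring flask gave 28.3 %, and by 2.50 min its target had fallen to 11.3 %, against 12.0 % in the flask.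

The runs are simulated with made-up constants; the scatter is artificial.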